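**Strategy**

Everything rests on seeing the trans-2,3-diaryl-dihydrofuran fused to ring A (O1–C2–C3–C3a–C7a) as a rearranged cyclopropane: C3a sits between the two oxygen-bearing carbons C7a and C4, so ring A is carried as a cyclohexane-1,3-dione. Its spirocyclopropane, made from the dione carbenoid and resveratrol trimethyl ether, opens at the 4-methoxyphenyl carbon and recloses through a carbonyl oxygen, turning the three-membered ring into the five-membered one and setting C2 trans to C3. The dione is grown on an enantioenriched 3-carboxy-dihydrobenzofuran (ring B unit), aromatized after the key step, and an acid-induced seven-membered Friedel–Crafts closure followed by dealkylation completes the route.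

Key step: step 10

Remark: ring A is the central benzene ring carrying furan ring 1 (formed in step 10), ring B the benzene ring carrying furan ring 2; each dihydrobenzofuran is numbered O1, C2, C3, C3a, C4–C7, C7a; BF stands for the (2S,3S)-4-bromo-6-methoxy-2-(4-methoxyphenyl)-2,3-dihydro-1-benzofuran-3-yl group; the sense of induction of the chiral dirhodium catalyst of step 4 is assumed by analogy, and the mirror-image catalyst is taken if a first run shows the opposite sense; for step 9, the catalyst enantiomer that delivers 20 is fixed in a first run.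

**Route**

Step 1
Reactants: 1 1-bromo-3,5-dimethoxybenzene; 2 methyl chlorooxoacetate
Product: 4 methyl 2-(2-bromo-6-hydroxy-4-methoxyphenyl)-2-oxoacetate, via dimethoxy keto ester 3 (not isolated)
Conditions: AlCl3 (3 equiv), CH2Cl2, 0 °C → rt; aq. HCl work-up
Reagents that add atoms: none
Why: Friedel–Crafts acylation should go para to one methoxy group and ortho to the other (the site between both methoxy groups is more hindered), and AlCl3 chelated between the new ketone and the neighbouring methoxy oxygen cleaves only that methyl ether.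

Step 2
Reactants: 4 methyl 2-(2-bromo-6-hydroxy-4-methoxyphenyl)-2-oxoacetate; 5 4-methoxybenzyl chloride
Product: 6 methyl 2-[2-bromo-4-methoxy-6-(4-methoxybenzyloxy)phenyl]-2-oxoacetate
Conditions: K2CO3, DMF, 40 °C
Reagents that add atoms: none
Why: Williamson etherification of the acidic phenol installs the benzylic CH2 that becomes C2 of furan ring 2 together with its 4-methoxyphenyl group.

Step 3
Reactants: 6 methyl 2-[2-bromo-4-methoxy-6-(4-methoxybenzyloxy)phenyl]-2-oxoacetate
Product: 8 methyl 2-[2-bromo-4-methoxy-6-(4-methoxybenzyloxy)phenyl]-2-diazoacetate, via tosylhydrazone 7 (not isolated)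
Conditions: TsNHNH2, MeOH, 60 °C; then DBU, CH2Cl2, rt
Reagents that add atoms: p-toluenesulfonyl hydrazide, Cc1ccc(cc1)S(=O)(=O)NN
Why: Condensation at the activated α-keto ester carbonyl and base-induced loss of sulfinate (Bamford–Stevens) should give the aryldiazoacetate.

Step 4
Reactants: 8 methyl 2-[2-bromo-4-methoxy-6-(4-methoxybenzyloxy)phenyl]-2-diazoacetate
Product: 9 methyl (2S,3R)-4-bromo-6-methoxy-2-(4-methoxyphenyl)-2,3-dihydro-1-benzofuran-3-carboxylate (2,3-cis)
Conditions: Rh2(R-PTTL)4 (1 mol %; dirhodium tetrakis[N-phthaloyl-(R)-tert-leucinate]), toluene, −60 °C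
Reagents that add atoms: none
Why: Enantioselective intramolecular 1,5 C–H insertion of the donor/acceptor rhodium carbenoid into the activated benzylic ether C–H closes furan ring 2 and sets C2 (S) under catalyst control, the cis ester being the kinetic product.

Step 5
Reactants: 9 methyl (2S,3R)-4-bromo-6-methoxy-2-(4-methoxyphenyl)-2,3-dihydro-1-benzofuran-3-carboxylate
Product: 10 methyl (2S,3S)-4-bromo-6-methoxy-2-(4-methoxyphenyl)-2,3-dihydro-1-benzofuran-3-carboxylate (2,3-trans; BF–CO2Me)
Conditions: NaOMe (0.3 equiv), MeOH, rt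
Reagents that add atoms: none
Why: Reversible deprotonation α to the ester epimerizes C3 to the thermodynamically favoured 2,3-trans isomer without touching C2.

Step 6
Reactants: 10 BF–CO2Me; 11 1-(triphenylphosphoranylidene)propan-2-one
Product: 13 (E)-4-BF-but-3-en-2-one, via aldehyde 12 (not isolated)
Conditions: i-Bu2AlH (1.1 equiv), CH2Cl2, −78 °C; MeOH quench; then 11, −78 °C → 40 °C
Reagents that add atoms: none
Why: Half-reduction of the ester to the aluminium hemiacetal and in situ Wittig olefination of the released aldehyde with the stabilized ylide should give the E-enone, so the configurationally labile α-aryl aldehyde is never isolated.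

Step 7
Reactants: 13 (E)-4-BF-but-3-en-2-one; 14 dimethyl malonate
Product: 17 5-BF-cyclohexane-1,3-dione, via Michael adduct 15 (not isolated), via cyclic keto ester 16 (not isolated)
Conditions: NaOMe, MeOH, rt → reflux; aq. NaOH, reflux; aq. HCl to pH 3, 60 °C
Reagents that add atoms: none
Why: Dimedone-type annulation (Michael addition of the weakly basic malonate anion, Dieckmann-type Claisen closure by the methyl ketone enolate, saponification, decarboxylation) builds ring A as a 5-substituted cyclohexane-1,3-dione and leaves the benzylic stereocentres untouched.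

Step 8
Reactants: 17 5-BF-cyclohexane-1,3-dione
Product: 18 2-diazo-5-BF-cyclohexane-1,3-dione
Conditions: 4-acetamidobenzenesulfonyl azide, Et3N, MeCN, 0 °C → rt
Reagents that add atoms: 4-acetamidobenzenesulfonyl azide, CC(=O)Nc1ccc(cc1)S(=O)(=O)N=[N+]=[N-]
Why: Regitz diazo transfer to the acidic C2 of the 1,3-dione.

Step 9
Reactants: 18 2-diazo-5-BF-cyclohexane-1,3-dione; 19 (E)-3,4',5-trimethoxystilbene
Product: 20 (1S,2S)-6-BF-1-(3,5-dimethoxyphenyl)-2-(4-methoxyphenyl)spiro[2.5]octane-4,8-dione
Conditions: 19 (3 equiv), Rh2(NTTL)4 (2 mol %; dirhodium tetrakis[N-(1,8-naphthaloyl)-tert-leucinate], as the antipode that gives (1S,2S)-20), PhF, 0 °C → rt, slow addition of 18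
Reagents that add atoms: none
Why: Cyclopropanation of the electron-rich trans-alkene by the electrophilic acceptor/acceptor rhodium carbenoid is stereospecific (trans-diaryl), and the chiral carboxylate ligands select the alkene face and hence the configuration of the cyclopropane carbon bearing the 3,5-dimethoxyphenyl group, the mismatched isomer being a diastereomer (remote ring B stereocentres) that is removable after step 10.

Step 10
Reactants: 20 (1S,2S)-6-BF-1-(3,5-dimethoxyphenyl)-2-(4-methoxyphenyl)spiro[2.5]octane-4,8-dione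
Product: 21 (2S,3S)-6-BF-3-(3,5-dimethoxyphenyl)-2-(4-methoxyphenyl)-3,5,6,7-tetrahydro-1-benzofuran-4(2H)-one
Conditions: Sc(OTf)3 (10 mol %), CH2Cl2, 0 °C → rt
Reagents that add atoms: none
Why: Sc(OTf)3 binds the 1,3-dione and the donor–acceptor cyclopropane ionizes at the bond between the spiro carbon and the 4-methoxyphenyl carbon, giving a scandium enolate and a 4-methoxybenzyl cation, and the enolate oxygen then closes on that cation; this is a Cloke–Wilson cyclopropyl ketone to dihydrofuran rearrangement, known under acid catalysis for cyclohexane-1,3-dione-2-spirocyclopropanes. The three-membered ring (spiro carbon and the two arylmethine carbons) thereby grows by one carbonyl carbon and its oxygen into the five-membered ring O1–C2–C3–C3a–C7a, the closure being a 5-exo-trig capture of the benzylic cation by the enolate oxygen. C3, which bears the 3,5-dimethoxyphenyl group, keeps all four bonds and therefore its configuration from step 9, and the new stereocentre C2 is set trans to it by substrate control, because the planar cation is captured on the face away from the C3 aryl group and the closure is reversible. The step needs regioselective cleavage of one of the two spiro bonds, which the para-methoxy donor secures, since the meta-dimethoxy ring cannot stabilize a cation at its own benzylic carbon. Either dione oxygen may close; the two products differ only at C6, which becomes an sp2 carbon in step 11.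

Step 11
Reactants: 21 (2S,3S)-6-BF-3-(3,5-dimethoxyphenyl)-2-(4-methoxyphenyl)-3,5,6,7-tetrahydro-1-benzofuran-4(2H)-one
Product: 22 (2S,3S)-6-BF-3-(3,5-dimethoxyphenyl)-2-(4-methoxyphenyl)-2,3-dihydro-1-benzofuran-4-ol
Conditions: LiN(SiMe3)2, THF, −78 °C; N-tert-butylbenzenesulfinimidoyl chloride, −78 °C → rt
Reagents that add atoms: none
Why: Kinetic deprotonation at C5 (α to the ketone of the vinylogous ester) and sulfinimidoyl chloride dehydrogenation give the cross-conjugated dienone, which tautomerizes to the phenol, so ring A becomes aromatic and the C6 epimers converge.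

Step 12
Reactants: 22 (2S,3S)-6-BF-3-(3,5-dimethoxyphenyl)-2-(4-methoxyphenyl)-2,3-dihydro-1-benzofuran-4-ol
Product: 23 (2S,3S)-6-BF-3-(3,5-dimethoxyphenyl)-4-isopropoxy-2-(4-methoxyphenyl)-2,3-dihydro-1-benzofuran
Conditions: 2-iodopropane, K2CO3, DMF, 60 °C
Reagents that add atoms: 2-iodopropane, CC(C)I
Why: Williamson etherification gives a bulky isopropyl ether that shields the neighbouring C5 of ring A for step 15 and is cleaved by BBr3 at the end.

Step 13
Reactants: 24 2,4-dimethoxybenzaldehyde
Product: 25 2,4-dimethoxystyrene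
Conditions: Ph3PCH3Br, KOt-Bu, THF, 0 °C → rt
Reagents that add atoms: methyltriphenylphosphonium bromide, C[P+](c1ccccc1)(c1ccccc1)c1ccccc1.[Br-]
Why: Wittig methylenation of the aldehyde.

Step 14
Reactants: 23 (2S,3S)-6-BF-3-(3,5-dimethoxyphenyl)-4-isopropoxy-2-(4-methoxyphenyl)-2,3-dihydro-1-benzofuran; 25 2,4-dimethoxystyrene
Product: 26 (2S,3S)-6-{(2S,3S)-4-[(E)-2-(2,4-dimethoxyphenyl)ethenyl]-6-methoxy-2-(4-methoxyphenyl)-2,3-dihydro-1-benzofuran-3-yl}-3-(3,5-dimethoxyphenyl)-4-isopropoxy-2-(4-methoxyphenyl)-2,3-dihydro-1-benzofuran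
Conditions: Pd(OAc)2 (5 mol %), P(o-tol)3 (10 mol %), K2CO3, DMF, 110 °C
Reagents that add atoms: none
Why: Mizoroki–Heck coupling at the ring B bromide gives the E-stilbene through syn insertion and syn β-hydride elimination.

Step 15
Reactants: 26 the E-stilbene of step 14
Product: 27 heptamethyl isopropyl ether of the target (all five stereocentres S)
Conditions: CF3CO2H (10 equiv), CH2Cl2 (2 mM), 0 °C → rt
Reagents that add atoms: none
Why: Protonation of the stilbene gives the benzylic cation stabilized by the ortho- and para-methoxy groups, which C7 of ring A (ortho to the furan oxygen, para to the isopropoxy group, C5 being shielded by the isopropyl group) traps in a seven-membered Friedel–Crafts closure analogous to the ε-viniferin to ampelopsin B cyclization, the new aryl-bearing stereocentre being set by the adjacent ring-fusion CH (aryl pseudo-axial on the face of that hydrogen, which is also the thermodynamic outcome of this reversible alkylation).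

Step 16
Reactants: 27 heptamethyl isopropyl ether of the target
Product: 28 CNP0154774.1 (target; all five stereocentres S)
Conditions: BBr3 (20 equiv), CH2Cl2, −78 °C → rt; MeOH then H2O
Reagents that add atoms: none
Why: BBr3 should cleave the seven methyl ethers and the isopropyl ether by bromide attack on the O-alkyl carbons of the boron-complexed ethers, and any reversible opening of the two benzylic ether rings under the Lewis acid returns the more stable trans isomers.

**Compound list**

1 | 1-bromo-3,5-dimethoxybenzene | COc1cc(Br)cc(OC)c1 | starting material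
2 | methyl chlorooxoacetate | COC(=O)C(=O)Cl | starting material
3 | methyl 2-(2-bromo-4,6-dimethoxyphenyl)-2-oxoacetate | COC(=O)C(=O)c1c(Br)cc(OC)cc1OC | intermediate
4 | methyl 2-(2-bromo-6-hydroxy-4-methoxyphenyl)-2-oxoacetate | COC(=O)C(=O)c1c(Br)cc(OC)cc1O | intermediate
5 | 4-methoxybenzyl chloride | COc1ccc(CCl)cc1 | starting material
6 | methyl 2-[2-bromo-4-methoxy-6-(4-methoxybenzyloxy)phenyl]-2-oxoacetate | COC(=O)C(=O)c1c(Br)cc(OC)cc1OCc1ccc(OC)cc1 | intermediate
7 | N-tosylhydrazone of 6 | COC(=O)C(=NNS(=O)(=O)c1ccc(C)cc1)c1c(Br)cc(OC)cc1OCc1ccc(OC)cc1 | intermediate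
8 | methyl 2-[2-bromo-4-methoxy-6-(4-methoxybenzyloxy)phenyl]-2-diazoacetate | COC(=O)C(=[N+]=[N-])c1c(Br)cc(OC)cc1OCc1ccc(OC)cc1 | intermediate
9 | methyl (2S,3R)-4-bromo-6-methoxy-2-(4-methoxyphenyl)-2,3-dihydro-1-benzofuran-3-carboxylate (cis) | COC(=O)[C@@H]1c2c(Br)cc(OC)cc2O[C@@H]1c1ccc(OC)cc1 | intermediate
10 | methyl (2S,3S)-4-bromo-6-methoxy-2-(4-methoxyphenyl)-2,3-dihydro-1-benzofuran-3-carboxylate (trans) | COC(=O)[C@H]1c2c(Br)cc(OC)cc2O[C@@H]1c1ccc(OC)cc1 | intermediate
11 | 1-(triphenylphosphoranylidene)propan-2-one | CC(=O)C=P(c1ccccc1)(c1ccccc1)c1ccccc1 | starting material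
12 | (2S,3S)-4-bromo-6-methoxy-2-(4-methoxyphenyl)-2,3-dihydro-1-benzofuran-3-carbaldehyde | O=C[C@H]1c2c(Br)cc(OC)cc2O[C@@H]1c1ccc(OC)cc1 | intermediate
13 | (E)-4-[(2S,3S)-4-bromo-6-methoxy-2-(4-methoxyphenyl)-2,3-dihydro-1-benzofuran-3-yl]but-3-en-2-one | CC(=O)/C=C/[C@H]1c2c(Br)cc(OC)cc2O[C@@H]1c1ccc(OC)cc1 | intermediate
14 | dimethyl malonate | COC(=O)CC(=O)OC | starting material
15 | dimethyl 2-(1-BF-3-oxobutyl)malonate (both epimers at the new CH) | COC(=O)C(C(=O)OC)C(CC(C)=O)[C@H]1c2c(Br)cc(OC)cc2O[C@@H]1c1ccc(OC)cc1 | intermediate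
16 | methyl 6-BF-2,4-dioxocyclohexane-1-carboxylate (sodium enolate in the flask; ring stereocentres mixed) | COC(=O)C1C(=O)CC(=O)CC1[C@H]1c2c(Br)cc(OC)cc2O[C@@H]1c1ccc(OC)cc1 | intermediate
17 | 5-BF-cyclohexane-1,3-dione | O=C1CC(=O)CC(C1)[C@H]1c2c(Br)cc(OC)cc2O[C@@H]1c1ccc(OC)cc1 | intermediate
18 | 2-diazo-5-BF-cyclohexane-1,3-dione | [N-]=[N+]=C1C(=O)CC(CC1=O)[C@H]1c2c(Br)cc(OC)cc2O[C@@H]1c1ccc(OC)cc1 | intermediate
19 | (E)-3,4',5-trimethoxystilbene | COc1ccc(/C=C/c2cc(OC)cc(OC)c2)cc1 | starting material
20 | (1S,2S)-6-BF-1-(3,5-dimethoxyphenyl)-2-(4-methoxyphenyl)spiro[2.5]octane-4,8-dione (trans-diaryl; both orientations of the C6 substituent) | O=C1CC(CC(=O)C12[C@H](c3cc(OC)cc(OC)c3)[C@H]2c2ccc(OC)cc2)[C@H]1c2c(Br)cc(OC)cc2O[C@@H]1c1ccc(OC)cc1 | intermediate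
21 | (2S,3S)-6-BF-3-(3,5-dimethoxyphenyl)-2-(4-methoxyphenyl)-3,5,6,7-tetrahydro-1-benzofuran-4(2H)-one (both C6 epimers) | COc1ccc(cc1)[C@H]1OC2=C([C@@H]1c1cc(OC)cc(OC)c1)C(=O)CC(C2)[C@H]1c2c(Br)cc(OC)cc2O[C@@H]1c1ccc(OC)cc1 | intermediate
22 | (2S,3S)-6-BF-3-(3,5-dimethoxyphenyl)-2-(4-methoxyphenyl)-2,3-dihydro-1-benzofuran-4-ol | COc1ccc(cc1)[C@H]1Oc2cc(cc(O)c2[C@@H]1c1cc(OC)cc(OC)c1)[C@H]1c2c(Br)cc(OC)cc2O[C@@H]1c1ccc(OC)cc1 | intermediate
23 | (2S,3S)-6-BF-3-(3,5-dimethoxyphenyl)-4-isopropoxy-2-(4-methoxyphenyl)-2,3-dihydro-1-benzofuran | COc1ccc(cc1)[C@H]1Oc2cc(cc(OC(C)C)c2[C@@H]1c1cc(OC)cc(OC)c1)[C@H]1c2c(Br)cc(OC)cc2O[C@@H]1c1ccc(OC)cc1 | intermediate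
24 | 2,4-dimethoxybenzaldehyde | COc1ccc(C=O)c(OC)c1 | starting material
25 | 2,4-dimethoxystyrene | COc1ccc(C=C)c(OC)c1 | intermediate
26 | 23 with the bromine replaced by an (E)-2-(2,4-dimethoxyphenyl)ethenyl group | COc1ccc(cc1)[C@H]1Oc2cc(cc(OC(C)C)c2[C@@H]1c1cc(OC)cc(OC)c1)[C@H]1c2c(/C=C/c3ccc(OC)cc3OC)cc(OC)cc2O[C@@H]1c1ccc(OC)cc1 | intermediate
27 | heptamethyl isopropyl ether of the target (isopropoxy on ring A, methoxy at the other seven oxygens; all stereocentres S) | COc1ccc([C@H]2Oc3c4c(cc(OC(C)C)c3[C@@H]2c2cc(OC)cc(OC)c2)[C@H]2c3c(cc(OC)cc3O[C@@H]2c2ccc(OC)cc2)C[C@H]4c2ccc(OC)cc2OC)cc1 | intermediate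
28 | CNP0154774.1 (all five stereocentres S) | Oc1ccc([C@H]2Oc3c4c(cc(O)c3[C@@H]2c2cc(O)cc(O)c2)[C@H]2c3c(cc(O)cc3O[C@@H]2c2ccc(O)cc2)C[C@H]4c2ccc(O)cc2O)cc1 | target

**Step count and risks**

Total step count: 16. Longest linear sequence: 15 steps (steps 1–12 and 14–16; step 13 is a one-step side branch).

Steps most likely to fail:

Step 9. Carbene transfer to a 1,2-disubstituted alkene may be slow, the carbenoid may attack the electron-rich arene rings instead, and catalyst control over the alkene face may be weak. The fallback replaces carbene transfer by a Michael-initiated ring closure and sets out from 17. Bromodimethylsulfonium bromide (Me2S, Br2, MeCN, 0 °C) is added across stilbene 19 to give [2-bromo-2-(3,5-dimethoxyphenyl)-1-(4-methoxyphenyl)ethyl]dimethylsulfonium bromide F1, with sulfur on the 4-methoxyphenyl carbon. With K2CO3 in EtOAc this loses HBr to the vinylsulfonium salt, dione 17 adds at the carbon bearing the 3,5-dimethoxyphenyl group, and the enolate displaces dimethyl sulfide by 3-exo-tet C-alkylation, which comes back to the route at 20. Both cyclopropane series form in this variant; because step 10 resets C2, its two trans products are diastereomers and the wanted one is separated there.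

Step 15. The cation may attack C5 instead of C7 of ring A, or add to the wrong face. The fallback blocks C5 with chlorine during aromatization and sets out from 21. Two rounds of LiN(SiMe3)2 and N-chlorosuccinimide give the 5,5-dichloro ketone F2. Li2CO3 and LiCl in DMF at 120 °C eliminate HCl to the 5-chloro-4-hydroxy compound F3, and 2-iodopropane with K2CO3 gives the isopropyl ether F4. The Heck coupling with 25 under the conditions of step 14 reacts only at the C–Br bond and gives the chloro stilbene F5. Acid closure as in step 15 can then reach only C7 and gives the 5-chloro analogue F6 of 27. Hydrogenolysis of the C–Cl bond (H2, Pd/C, NaOAc, MeOH/EtOAc) comes back to the route at 27.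

Step 16. The Lewis acid may open the two 2-aryl-dihydrofuran rings and trigger skeletal rearrangement, or dealkylation may stay incomplete. The fallback switches to nucleophilic dealkylation and sets out from 27. BCl3 at −78 °C removes only the isopropyl group to give the ring A phenol heptamethyl ether F7. NaSEt in DMF at 130 °C then cleaves the seven methyl ethers by SN2 attack at the methyl carbons without a strong acid, which comes back to the route at 28.

Further compounds
F1 | step 9 | [2-bromo-2-(3,5-dimethoxyphenyl)-1-(4-methoxyphenyl)ethyl]dimethylsulfonium bromide | C[S+](C)C(c1ccc(OC)cc1)C(Br)c1cc(OC)cc(OC)c1.[Br-]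
F2 | step 15 | 5,5-dichloro derivative of 21 | COc1ccc(cc1)[C@H]1OC2=C([C@@H]1c1cc(OC)cc(OC)c1)C(=O)C(Cl)(Cl)C(C2)[C@H]1c2c(Br)cc(OC)cc2O[C@@H]1c1ccc(OC)cc1
F3 | step 15 | 5-chloro derivative of 22 | COc1ccc(cc1)[C@H]1Oc2cc(c(Cl)c(O)c2[C@@H]1c1cc(OC)cc(OC)c1)[C@H]1c2c(Br)cc(OC)cc2O[C@@H]1c1ccc(OC)cc1
F4 | step 15 | 5-chloro derivative of 23 | COc1ccc(cc1)[C@H]1Oc2cc(c(Cl)c(OC(C)C)c2[C@@H]1c1cc(OC)cc(OC)c1)[C@H]1c2c(Br)cc(OC)cc2O[C@@H]1c1ccc(OC)cc1
F5 | step 15 | 5-chloro derivative of 26 | COc1ccc(cc1)[C@H]1Oc2cc(c(Cl)c(OC(C)C)c2[C@@H]1c1cc(OC)cc(OC)c1)[C@H]1c2c(/C=C/c3ccc(OC)cc3OC)cc(OC)cc2O[C@@H]1c1ccc(OC)cc1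
F6 | step 15 | ring A chloro derivative of 27 | COc1ccc([C@H]2Oc3c4c(c(Cl)c(OC(C)C)c3[C@@H]2c2cc(OC)cc(OC)c2)[C@H]2c3c(cc(OC)cc3O[C@@H]2c2ccc(OC)cc2)C[C@H]4c2ccc(OC)cc2OC)cc1
F7 | step 16 | ring A phenol heptamethyl ether of the target | COc1ccc([C@H]2Oc3c4c(cc(O)c3[C@@H]2c2cc(OC)cc(OC)c2)[C@H]2c3c(cc(OC)cc3O[C@@H]2c2ccc(OC)cc2)C[C@H]4c2ccc(OC)cc2OC)cc1
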